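## Retrosynthetic overview

1. Late stage: the 6α‑acetoxy‑7β‑ol comes from a 7‑ketone (α‑face oxygenation of its C6 enolate, acetylation, axial hydride delivery at C7). The (12Z)‑diene comes from a C12 aldehyde by Z‑selective iodo‑olefination and Stille vinylation.
2. Key disconnection: C1–C2, C9–C10 and C8–O are cut together, back to the open‑chain enyne–ene tert‑butyl carbonate 15. Forward, ring A closes first (C1–C2), ring B second (C9–C10), and a temporary 7,8‑carbonate ring third.
3. Enabling feature: the quaternary ring‑fusion carbon C10, its methyl C20 and the neighbouring ring‑A methylene C1 are an isopropenyl group in disguise. Its CH2 carbon can attack a gold‑activated ethynyl group (C2≡C3) on the gem‑dimethyl carbon C4 and leave a tertiary cation at C10. The methyl‑bearing tertiary carbinol C8 next to the C7 carbinol in ring B lets an E‑trisubstituted alkene and an allylic carbonate finish the cascade.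
4. 15 comes from alkynal 7 and alkenyl iodide 11 (Nozaki–Hiyama–Kishi coupling); 7 comes from 2‑methylcyclohex‑2‑en‑1‑one by asymmetric conjugate addition/methylation and Eschenmoser–Tanabe fragmentation of that temporary ring.

Key step: step 11

Remark: atoms are numbered as in labdane (ring A: C1–C5, C10; ring B: C5–C10; side chain C11–C16; C17 on C8, C18/C19 on C4, C20 on C10); "labdane" means 5α‑H, 9α‑H, 10β‑CH3, and α is the face opposite C20.
Assumption: the ferrocenyl diphosphine enantiomer named in step 1 is taken to direct the Grignard reagent to the Si face of C3 of 1; if its sense of induction is the opposite, its mirror image is used.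

## Route

Step 1
Reactants: 1 2-methylcyclohex-2-en-1-one
Product: 3 (R)-2,2-dimethyl-3-(prop-1-en-2-yl)cyclohexan-1-one, via bromomagnesium enolate 2 (not isolated)
Conditions: isopropenylMgBr, CuBr·SMe2 (5 mol %), (R)-1-[(S)-2-(diphenylphosphino)ferrocenyl]ethyldicyclohexylphosphine (6 mol %), t-BuOMe, −75 °C; then MeI, DMPU, −75 to 0 °C
Reagents that add atoms: isopropenylmagnesium bromide, C=C(C)[Mg]Br; iodomethane, CI
Why: Copper-catalysed asymmetric conjugate addition of the alkenyl Grignard reagent (ligand-controlled Si-face attack at C3 sets the R stereocentre, the later C5) gives a magnesium enolate that is C-methylated regiospecifically at C2 (tandem conjugate addition–enolate alkylation), making that carbon the gem-dimethyl centre.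

Step 2
Reactants: 3 (R)-2,2-dimethyl-3-(prop-1-en-2-yl)cyclohexan-1-one
Product: 4 (R)-6,6-dimethyl-5-(prop-1-en-2-yl)cyclohex-2-en-1-one
Conditions: IBX, DMSO, 70 °C
Reagents that add atoms: none
Why: IBX dehydrogenation of a ketone through its enol should be regiospecific because the other α-carbon is quaternary; the stereocentre is not touched.

Step 3
Reactants: 4 (R)-6,6-dimethyl-5-(prop-1-en-2-yl)cyclohex-2-en-1-one
Product: 5 (1S,4R,6S)-3,3-dimethyl-4-(prop-1-en-2-yl)-7-oxabicyclo[4.1.0]heptan-2-one
Conditions: H2O2 (30 % aq), NaOH (cat.), MeOH, 0 °C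
Reagents that add atoms: hydrogen peroxide, OO
Why: Weitz–Scheffer nucleophilic epoxidation attacks only the electron-poor enone alkene and leaves the isopropenyl group alone; attack anti to the isopropenyl group is expected, but the epoxide configuration is lost in step 4.

Step 4
Reactants: 5 (1S,4R,6S)-3,3-dimethyl-4-(prop-1-en-2-yl)-7-oxabicyclo[4.1.0]heptan-2-one
Product: 7 (R)-4,4-dimethyl-3-(prop-1-en-2-yl)hex-5-ynal, via epoxy tosylhydrazone 6 (not isolated)
Conditions: TsNHNH2, CH2Cl2/AcOH (1:1), −20 °C to rt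
Reagents that add atoms: none
Why: Eschenmoser–Tanabe fragmentation: the tosylhydrazone opens the epoxide and fragments with loss of N2 and sulfinate, so the carbonyl carbon and its α-carbon become the terminal alkyne (C3≡C2) on the quaternary carbon and the β-carbon becomes the aldehyde (C7); the stereocentre is untouched.

Step 5
Reactants: 8 pent-3-yn-1-ol
Product: 9 benzyl pent-3-yn-1-yl carbonate
Conditions: CbzCl, pyridine, CH2Cl2, 0 °C
Reagents that add atoms: benzyl chloroformate, O=C(Cl)OCc1ccccc1
Why: Acylation of the primary alcohol gives a carbonate that is non-nucleophilic towards cations in step 11 and is removed by hydrogenolysis in step 12.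

Step 6
Reactants: 9 benzyl pent-3-yn-1-yl carbonate
Product: 11 benzyl [(3E)-4-iodopent-3-en-1-yl] carbonate, via alkenylzirconocene chloride 10 (not isolated)
Conditions: Cp2Zr(H)Cl, THF, rt to 40 °C; then I2, 0 °C
Reagents that add atoms: iodine, II
Why: syn-Hydrozirconation, equilibrated with a slight excess of the hydride, should place zirconium on the less hindered methyl-bearing alkyne carbon; iodinolysis with retention then gives the E-iodoalkene (C8, C9, C11, C12 and C17 of the target).

Step 7
Reactants: 7 (R)-4,4-dimethyl-3-(prop-1-en-2-yl)hex-5-ynal; 11 benzyl [(3E)-4-iodopent-3-en-1-yl] carbonate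
Product: 12 benzyl [(3E,5RS,7R)-5-hydroxy-4,8,8-trimethyl-7-(prop-1-en-2-yl)dec-3-en-9-yn-1-yl] carbonate (C5 epimers)
Conditions: CrCl2 (4 equiv), NiCl2 (2 mol %), DMSO, rt
Reagents that add atoms: none
Why: Nozaki–Hiyama–Kishi coupling adds the alkenylchromium reagent chemoselectively to the aldehyde with retention of the E geometry and tolerates the carbonate and the terminal alkyne; the new carbinol centre forms unselectively and is erased in step 8.

Step 8
Reactants: 12 benzyl [(3E,5RS,7R)-5-hydroxy-4,8,8-trimethyl-7-(prop-1-en-2-yl)dec-3-en-9-yn-1-yl] carbonate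
Product: 13 benzyl [(3E,7R)-4,8,8-trimethyl-5-oxo-7-(prop-1-en-2-yl)dec-3-en-9-yn-1-yl] carbonate
Conditions: Dess–Martin periodinane, NaHCO3, CH2Cl2, 0 °C to rt
Reagents that add atoms: none
Why: Dess–Martin oxidation of the allylic alcohol converges both epimers on one enone without touching alkyne, alkenes or carbonate.

Step 9
Reactants: 13 benzyl [(3E,7R)-4,8,8-trimethyl-5-oxo-7-(prop-1-en-2-yl)dec-3-en-9-yn-1-yl] carbonate
Product: 14 benzyl [(3E,5R,7R)-5-hydroxy-4,8,8-trimethyl-7-(prop-1-en-2-yl)dec-3-en-9-yn-1-yl] carbonate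
Conditions: (S)-2-methyl-CBS-oxazaborolidine [(S)-tetrahydro-1-methyl-3,3-diphenyl-1H,3H-pyrrolo[1,2-c][1,3,2]oxazaborole] (20 mol %), catecholborane, toluene, −78 °C
Reagents that add atoms: none
Why: Corey–Bakshi–Shibata reduction: the α-methylalkenyl group acts as the large substituent, so the (S)-catalyst should give the (5R)-carbinol (future 7α-oxygen) under reagent control, and catecholborane at −78 °C does not hydroborate the alkyne or alkenes.

Step 10
Reactants: 14 benzyl [(3E,5R,7R)-5-hydroxy-4,8,8-trimethyl-7-(prop-1-en-2-yl)dec-3-en-9-yn-1-yl] carbonate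
Product: 15 benzyl [(3E,5R,7R)-5-[(tert-butoxycarbonyl)oxy]-4,8,8-trimethyl-7-(prop-1-en-2-yl)dec-3-en-9-yn-1-yl] carbonate
Conditions: Boc2O, DMAP (cat.), Et3N, CH2Cl2, rt
Reagents that add atoms: di-tert-butyl dicarbonate, CC(C)(C)OC(=O)OC(=O)OC(C)(C)C
Why: DMAP-catalysed acylation turns the C7 oxygen into a tert-butyl carbonate, which is too electron-poor to trap the C10 cation through its ether oxygen but can capture the C8 cation through its carbonyl oxygen.

Step 11
Reactants: 15 benzyl [(3E,5R,7R)-5-[(tert-butoxycarbonyl)oxy]-4,8,8-trimethyl-7-(prop-1-en-2-yl)dec-3-en-9-yn-1-yl] carbonate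
Product: 16 benzyl 7α,8α-carbonyldioxy-13,14,15,16-tetranorlabd-2-en-12-yl carbonate
Conditions: Ph3PAuNTf2 (5 mol %), CH2Cl2, 0 °C to rt
Reagents that add atoms: none
Why: Proposed new method: the cationic monovalent-gold catalyst activates the terminal alkyne, the CH2 carbon of the isopropenyl group (C1) attacks the terminal alkyne carbon C2 (6-endo-dig, ring A) leaving a tertiary cation at C10 and a vinyl–gold bond at C3, C9 of the E-trisubstituted alkene adds to C10 (6-endo-trig, ring B), and the carbonyl oxygen of the allylic tert-butyl carbonate captures the tertiary C8 cation (5-exo-trig, temporary dioxolanone ring) with loss of 2-methylpropene, the released proton cleaving the C3–Au bond and returning the catalyst. The closest known reaction types are the gold-catalysed 6-endo-dig cyclization of 1,5-enynes bearing a 1,1-disubstituted alkene, gold-catalysed alkyne-initiated polyene cyclizations ended by oxygen nucleophiles, and cation–olefin cyclizations terminated by tert-butyl carbonates; their union on a polyene branched at C5 has no direct precedent. C10 is set by the C5 stereocentre through a chair–chair transition state in which the C6 chain is equatorial on ring A, the C7 carbonate is axial on the α-face (free of allylic strain with C17 and placed to reach the α-face of C8) and C9 adds anti to the new C1–C2 bond (C20 axial, trans to H5); C9 is set by the E geometry of the alkene (C11 equatorial) and C8 by anti addition across C8=C9 (oxygen α-equatorial, C17 β-axial). The step needs 6-endo closure instead of 5-endo closure or skeletal rearrangement, which the tertiary character of C10 and the hydrogen-free quaternary propargylic C4 should secure, and it needs ring-B closure to outrun proton loss from C10, for which the trisubstituted alkene is held in a six-membered transition state and the counter-ion is non-basic.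

Step 12
Reactants: 16 benzyl 7α,8α-carbonyldioxy-13,14,15,16-tetranorlabd-2-en-12-yl carbonate
Product: 17 7α,8α-carbonyldioxy-13,14,15,16-tetranorlabdan-12-ol
Conditions: H2 (1 atm), Pd/C, EtOAc, rt
Reagents that add atoms: none
Why: Heterogeneous hydrogenation saturates the unhindered cis-disubstituted C2=C3 alkene and hydrogenolyses the benzyl carbonate in the same operation; the cyclic carbonate and all stereocentres are untouched.

Step 13
Reactants: 17 7α,8α-carbonyldioxy-13,14,15,16-tetranorlabdan-12-ol
Product: 18 7α,8α-carbonyldioxy-13,14,15,16-tetranorlabdan-12-al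
Conditions: Dess–Martin periodinane, NaHCO3, CH2Cl2, rt
Reagents that add atoms: none
Why: Dess–Martin oxidation of the primary alcohol gives the aldehyde; because O8 is tied up in the carbonate no lactol can form.

Step 14
Reactants: 18 7α,8α-carbonyldioxy-13,14,15,16-tetranorlabdan-12-al
Product: 19 (12Z)-13-iodo-7α,8α-carbonyldioxy-14,15-dinorlabd-12-ene
Conditions: Ph3P(Et)I, n-BuLi, THF; I2, −78 °C; NaHMDS, −20 °C; then 18, −78 °C
Reagents that add atoms: ethyltriphenylphosphonium iodide, CC[P+](c1ccccc1)(c1ccccc1)c1ccccc1.[I-]; iodine, II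
Why: Stork–Zhao olefination with the α-iodo ylide should give the Z-iodoalkene (iodine cis to C11) under kinetic control at −78 °C, where the aldehyde reacts far faster than the cyclic carbonate.

Step 15
Reactants: 19 (12Z)-13-iodo-7α,8α-carbonyldioxy-14,15-dinorlabd-12-ene
Product: 20 (12Z)-7α,8α-carbonyldioxylabda-12,14-diene
Conditions: tributyl(vinyl)stannane, Pd(PPh3)4 (5 mol %), CuI (10 mol %), DMF, 40 °C
Reagents that add atoms: tributyl(vinyl)stannane, C=C[Sn](CCCC)(CCCC)CCCC
Why: Stille coupling replaces iodine by vinyl with retention of the alkene geometry, giving the (12Z)-12,14-diene under neutral conditions.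

Step 16
Reactants: 20 (12Z)-7α,8α-carbonyldioxylabda-12,14-diene
Product: 21 (12Z)-labda-12,14-diene-7α,8α-diol
Conditions: NaOH (aq), MeOH/THF, rt
Reagents that add atoms: none
Why: Saponification at the carbonyl carbon of the five-membered carbonate frees the diol with O7 and O8 retained; the diene is inert to base.

Step 17
Reactants: 21 (12Z)-labda-12,14-diene-7α,8α-diol
Product: 22 (12Z)-8α-hydroxylabda-12,14-dien-7-one
Conditions: Dess–Martin periodinane, NaHCO3, CH2Cl2, 0 °C
Reagents that add atoms: none
Why: Only the secondary axial 7α-alcohol can be oxidised (8-OH is tertiary), which removes the C7 centre that served the cascade and gives the ketone needed to functionalise C6.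

Step 18
Reactants: 22 (12Z)-8α-hydroxylabda-12,14-dien-7-one
Product: 24 (12Z)-6α,8α-dihydroxylabda-12,14-dien-7-one, via dipotassium dianion 23 (not isolated)
Conditions: KHMDS (2.5 equiv), THF, −78 °C; then 2-(phenylsulfonyl)-3-phenyloxaziridine, −78 °C; NH4Cl (aq)
Reagents that add atoms: 2-(phenylsulfonyl)-3-phenyloxaziridine, O=S(=O)(c1ccccc1)N1OC1c1ccccc1
Why: Enolate hydroxylation with a Davis oxaziridine: C8 is quaternary so the ketone enolises only towards C6, and the β-face is shielded by the axial methyls C19 and C20, so oxygen should arrive from the α-face and give the equatorial 6α-alcohol.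

Step 19
Reactants: 24 (12Z)-6α,8α-dihydroxylabda-12,14-dien-7-one
Product: 25 (12Z)-6α-acetoxy-8α-hydroxylabda-12,14-dien-7-one
Conditions: Ac2O, pyridine, DMAP (cat.), CH2Cl2, 0 °C to rt
Reagents that add atoms: acetic anhydride, CC(=O)OC(C)=O
Why: Acetylation takes the only secondary hydroxyl; the hindered tertiary 8-OH is not acylated under these conditions, and with C7 still a ketone no 6/7 regiochemical question arises.

Step 20
Reactants: 25 (12Z)-6α-acetoxy-8α-hydroxylabda-12,14-dien-7-one
Product: 26 (12Z)-6α-acetoxylabda-12,14-diene-7β,8α-diol (target CNP0138393.1)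
Conditions: NaBH4, MeOH/CH2Cl2, −40 °C; AcOH quench
Reagents that add atoms: none
Why: Axial hydride attack at C7 from the α-face (only H5 and H9 are syn-axial, whereas the equatorial approach is obstructed by the axial C17 methyl) should give the equatorial 7β-alcohol; low temperature and an acidic quench are chosen to suppress acetyl migration.

## Compound list

1 | 2-methylcyclohex-2-en-1-one | CC1=CCCCC1=O | starting material
2 | bromomagnesium (R)-2-methyl-3-(prop-1-en-2-yl)cyclohex-1-en-1-olate | Br[Mg]OC1=C(C)[C@@H](C(C)=C)CCC1 | intermediate (not isolated)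
3 | (R)-2,2-dimethyl-3-(prop-1-en-2-yl)cyclohexan-1-one | O=C1CCC[C@H](C(C)=C)C1(C)C | intermediate
4 | (R)-6,6-dimethyl-5-(prop-1-en-2-yl)cyclohex-2-en-1-one | O=C1C=CC[C@H](C(C)=C)C1(C)C | intermediate
5 | (1S,4R,6S)-3,3-dimethyl-4-(prop-1-en-2-yl)-7-oxabicyclo[4.1.0]heptan-2-one (epoxide anti to isopropenyl) | O=C1[C@H]2O[C@H]2C[C@H](C(C)=C)C1(C)C | intermediate
6 | 4-methylbenzenesulfonylhydrazone of 5 | Cc1ccc(cc1)S(=O)(=O)NN=C1[C@H]2O[C@H]2C[C@H](C(C)=C)C1(C)C | intermediate (not isolated)
7 | (R)-4,4-dimethyl-3-(prop-1-en-2-yl)hex-5-ynal | C#CC(C)(C)[C@@H](C(C)=C)CC=O | intermediate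
8 | pent-3-yn-1-ol | CC#CCCO | starting material
9 | benzyl pent-3-yn-1-yl carbonate | CC#CCCOC(=O)OCc1ccccc1 | intermediate
10 | chlorobis(cyclopentadienyl)[(2E)-5-{[(benzyloxy)carbonyl]oxy}pent-2-en-2-yl]zirconium | C/C(=C\CCOC(=O)OCc1ccccc1)[Zr](Cl)(C1C=CC=C1)C1C=CC=C1 | intermediate (not isolated)
11 | benzyl [(3E)-4-iodopent-3-en-1-yl] carbonate | C/C(I)=C\CCOC(=O)OCc1ccccc1 | intermediate
12 | benzyl [(3E,5RS,7R)-5-hydroxy-4,8,8-trimethyl-7-(prop-1-en-2-yl)dec-3-en-9-yn-1-yl] carbonate (C5 epimers) | C#CC(C)(C)[C@@H](C(C)=C)CC(O)/C(C)=C/CCOC(=O)OCc1ccccc1 | intermediate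
13 | benzyl [(3E,7R)-4,8,8-trimethyl-5-oxo-7-(prop-1-en-2-yl)dec-3-en-9-yn-1-yl] carbonate | C#CC(C)(C)[C@@H](C(C)=C)CC(=O)/C(C)=C/CCOC(=O)OCc1ccccc1 | intermediate
14 | benzyl [(3E,5R,7R)-5-hydroxy-4,8,8-trimethyl-7-(prop-1-en-2-yl)dec-3-en-9-yn-1-yl] carbonate | C#CC(C)(C)[C@@H](C(C)=C)C[C@@H](O)/C(C)=C/CCOC(=O)OCc1ccccc1 | intermediate
15 | benzyl [(3E,5R,7R)-5-[(tert-butoxycarbonyl)oxy]-4,8,8-trimethyl-7-(prop-1-en-2-yl)dec-3-en-9-yn-1-yl] carbonate | C#CC(C)(C)[C@@H](C(C)=C)C[C@@H](OC(=O)OC(C)(C)C)/C(C)=C/CCOC(=O)OCc1ccccc1 | intermediate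
16 | benzyl 7α,8α-carbonyldioxy-13,14,15,16-tetranorlabd-2-en-12-yl carbonate | O=C(OCc1ccccc1)OCC[C@H]1[C@]2(C)OC(=O)O[C@@H]2C[C@H]3C(C)(C)C=CC[C@@]31C | intermediate
17 | 7α,8α-carbonyldioxy-13,14,15,16-tetranorlabdan-12-ol | OCC[C@H]1[C@]2(C)OC(=O)O[C@@H]2C[C@H]3C(C)(C)CCC[C@@]31C | intermediate
18 | 7α,8α-carbonyldioxy-13,14,15,16-tetranorlabdan-12-al | O=CC[C@H]1[C@]2(C)OC(=O)O[C@@H]2C[C@H]3C(C)(C)CCC[C@@]31C | intermediate
19 | (12Z)-13-iodo-7α,8α-carbonyldioxy-14,15-dinorlabd-12-ene | C/C(I)=C/C[C@H]1[C@]2(C)OC(=O)O[C@@H]2C[C@H]3C(C)(C)CCC[C@@]31C | intermediate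
20 | (12Z)-7α,8α-carbonyldioxylabda-12,14-diene | C=C/C(C)=C\C[C@H]1[C@]2(C)OC(=O)O[C@@H]2C[C@H]3C(C)(C)CCC[C@@]31C | intermediate
21 | (12Z)-labda-12,14-diene-7α,8α-diol | C=C/C(C)=C\C[C@H]1[C@](C)(O)[C@H](O)C[C@H]2C(C)(C)CCC[C@@]21C | intermediate
22 | (12Z)-8α-hydroxylabda-12,14-dien-7-one | C=C/C(C)=C\C[C@H]1[C@](C)(O)C(=O)C[C@H]2C(C)(C)CCC[C@@]21C | intermediate
23 | dipotassium 8-alkoxide 6-en-7-olate of 22 | C=C/C(C)=C\C[C@H]1[C@](C)(O[K])C(O[K])=C[C@H]2C(C)(C)CCC[C@@]21C | intermediate (not isolated)
24 | (12Z)-6α,8α-dihydroxylabda-12,14-dien-7-one | C=C/C(C)=C\C[C@H]1[C@](C)(O)C(=O)[C@H](O)[C@H]2C(C)(C)CCC[C@@]21C | intermediate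
25 | (12Z)-6α-acetoxy-8α-hydroxylabda-12,14-dien-7-one | C=C/C(C)=C\C[C@H]1[C@](C)(O)C(=O)[C@H](OC(C)=O)[C@H]2C(C)(C)CCC[C@@]21C | intermediate
26 | (12Z)-6α-acetoxylabda-12,14-diene-7β,8α-diol | C=C/C(C)=C\C[C@H]1[C@](C)(O)[C@@H](O)[C@H](OC(C)=O)[C@H]2C(C)(C)CCC[C@@]21C | target

## Step count and risks

Total: 20 steps. Longest linear sequence: 18 steps (steps 1–4 and 7–20); steps 5–6 make the second fragment.

**Step 11 (proposed new method).** The C10 cation formed after the first ring closure may lose a proton (towards C1, C5 or C20) faster than the C8=C9 alkene captures it, or ring B may close through the cis-fused pathway. The fallback makes the two C–C bonds in two separate known cationic operations. Setting out from 15, gold-catalysed hydroxycyclization (Ph3PAuNTf2 cat., 1,4-dioxane/H2O, rt) lets water intercept the C10 cation. It should give the monocyclic tertiary alcohol benzyl [(3E,5R)-5-[(tert-butoxycarbonyl)oxy]-6-[(1S)-2-hydroxy-2,6,6-trimethylcyclohex-4-en-1-yl]-4-methylhex-3-en-1-yl] carbonate F1 (either carbinol epimer serves). Ionization of F1 with BF3·OEt2 in CH2Cl2 at −78 °C, where elimination is slow, then performs the carbonate-terminated cation–olefin closure of ring B and comes back to the route at 16.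

**Step 1.** Facial selectivity of the copper-catalysed addition to an α-substituted enone may be low. Setting out from 1, the same tandem addition–methylation without chiral ligand (isopropenylMgBr, CuBr·SMe2 cat., THF, −40 °C; then MeI, DMPU) gives racemic 2,2-dimethyl-3-(prop-1-en-2-yl)cyclohexan-1-one F2. F2 is resolved by preparative chromatography on a chiral stationary phase; (S)-2,2-dimethyl-3-(prop-1-en-2-yl)cyclohexan-1-one F3 is discarded and the (R)-ketone is 3, where the route is rejoined.

**Step 14.** Z-selectivity of the iodo-olefination may erode. Setting out from 18, Still–Gennari olefination with methyl 2-[bis(2,2,2-trifluoroethoxy)phosphoryl]propanoate (KHMDS, 18-crown-6, THF, −78 °C) should give methyl (12Z)-7α,8α-carbonyldioxy-15-norlabd-12-en-14-oate F4. Reduction with i-Bu2AlH (CH2Cl2, −78 °C, ester ahead of the cyclic carbonate) gives (12Z)-7α,8α-carbonyldioxy-15-norlabd-12-en-14-ol F5. MnO2 oxidation gives (12Z)-7α,8α-carbonyldioxy-15-norlabd-12-en-14-al F6, and Wittig methylenation (Ph3P=CH2, THF, −78 to 0 °C) comes back to the route at 20.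

## Further compounds

F1 | step 11 | benzyl [(3E,5R)-5-[(tert-butoxycarbonyl)oxy]-6-[(1S)-2-hydroxy-2,6,6-trimethylcyclohex-4-en-1-yl]-4-methylhex-3-en-1-yl] carbonate (carbinol epimers) | CC1(O)CC=CC(C)(C)[C@@H]1C[C@@H](OC(=O)OC(C)(C)C)/C(C)=C/CCOC(=O)OCc1ccccc1
F2 | step 1 | racemic 2,2-dimethyl-3-(prop-1-en-2-yl)cyclohexan-1-one | O=C1CCCC(C(C)=C)C1(C)C
F3 | step 1 | (S)-2,2-dimethyl-3-(prop-1-en-2-yl)cyclohexan-1-one | O=C1CCC[C@@H](C(C)=C)C1(C)C
F4 | step 14 | methyl (12Z)-7α,8α-carbonyldioxy-15-norlabd-12-en-14-oate | COC(=O)/C(C)=C\C[C@H]1[C@]2(C)OC(=O)O[C@@H]2C[C@H]3C(C)(C)CCC[C@@]31C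
F5 | step 14 | (12Z)-7α,8α-carbonyldioxy-15-norlabd-12-en-14-ol | OC/C(C)=C\C[C@H]1[C@]2(C)OC(=O)O[C@@H]2C[C@H]3C(C)(C)CCC[C@@]31C
F6 | step 14 | (12Z)-7α,8α-carbonyldioxy-15-norlabd-12-en-14-al | O=C/C(C)=C\C[C@H]1[C@]2(C)OC(=O)O[C@@H]2C[C@H]3C(C)(C)CCC[C@@]31C
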